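Amounts first, as fractions of the starting material charged: the free catalyst is 0.0100 and the coupling partner 0.900. The scavenger is 0.650 in north and 1.90 in east, and the new flasks amber, teal and red carry 1.20, 1.80 and 2.70.

| setting | north | east | amber | teal | red |
|---|---|---|---|---|---|
| starting material | 0.20 M | 0.20 M | 0.20 M | 0.20 M | 0.20 M |
| coupling partner | 0.18 M | 0.18 M | 0.180 M | 0.180 M | 0.180 M |
| scavenger | 0.13 M | 0.38 M | 0.240 M | 0.360 M | 0.540 M |
| free catalyst | 2 mM | 2 mM | 2.0 mM | 2.0 mM | 2.0 mM |
| remark | run made earlier | run made earlier |  |  |  |
| time |  |  | 8.0 h | 8.0 h | 8.0 h |

| run | time / h | starting material / % | target / % |
|---|---|---|---|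
| north | 0.667 | 96.2 | 5.6 |
| north | 1.00 | 92.0 | 5.8 |
| north | 2.00 | 90.2 | 13.4 |
| north | 3.00 | 81.8 | 18.6 |
| north | 5.00 | 71.1 | 28.4 |
| north | 8.00 | 58.6 | 39.8 |
| east | 0.500 | 97.1 | 2.2 |
| east | 1.50 | 90.3 | 7.6 |
| east | 3.00 | 81.9 | 17.5 |
| east | 4.00 | 76.4 | 23.0 |
| east | 6.00 | 66.5 | 34.9 |
| east | 8.00 | 58.8 | 44.4 |

(readings scatter by 1 percentage point)

- for released group the idle adduct is counted in
- steps thought possible: starting material + free catalyst <-> catalyst intermediate A; catalyst intermediate B <-> released group + catalyst intermediate C; scavenger + released group -> scavenged by-product; coupling partner + released group <-> idle adduct; catalyst intermediate C -> catalyst intermediate D; coupling partner + catalyst intermediate A -> catalyst intermediate B; catalyst intermediate D -> free catalyst + target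

1. part of the starting material that has reacted at the end, amber
2. part of the starting material that has reacted at the end, teal
3. part of the starting material that has reacted at the end, red
4. what raising the concentration of scavenger from its lowest to its highest value here does to the part of the starting material that has reacted (changes below 5 percentage points count as none) (it falls / it rises / no change)

In the first instants, starting material binds free catalyst as catalyst intermediate A and coupling partner joins it. The cycle through catalyst intermediates B, C and D then hands back free catalyst and target, sending out released group for the scavenger to catch. The catalyst must turn many times: by 8.00 h, north has used 41.4 starting material per catalyst.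

In the middle, at 3.00 h, north and east read 81.8% and 81.9% of starting material, although east holds 2.92 times the scavenger. At the end they read 58.6% and 58.8%. If one released group leaves per starting material reacted, north still keeps 0.236 of scavenger then. What could matter is released group returning to catalyst intermediate C before the scavenger catches it, so we compare the two runs for a slower flask on the side with less scavenger.

Dividing the amount reacted in east by that in north at one time removes time from the comparison. Our number is −0.00451, give or take 0.0318 from the scatter of the two readings. This is the scavenger order, the logarithm of the ratio of amounts reacted over the logarithm of the ratio of scavenger charges. A shift of 5 percentage points between amber and red needs an order of 0.141, larger than that uncertainty. So, if the order holds up to red's charge, we expect amber, teal and red each near 41.3%, the mean reacted in the two runs.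

The forecast gave 41.3% (39% to 43.5%) for amber, 41.3% (39% to 43.5%) for teal, 41.5% (38.5% to 44.5%) for red and no change, reading the two runs thus: “Scavenger therefore has no visible kinetic effect”.

The flasks give 42.5%, 42.5% and 42.6%, which is no change, with a change of 0.13 points.

    starting material + free catalyst ⇌ catalyst intermediate A (K = 3.10 /M, k = 300 /M/h)
    catalyst intermediate B ⇌ released group + catalyst intermediate C (K = 0.280 M, k = 32.0 /h)
    scavenger + released group → scavenged by-product (k = 45.0 /M/h)
    coupling partner + released group ⇌ idle adduct, settled at all times (K = 11.0 /M)
    catalyst intermediate C → catalyst intermediate D (k = 53.0 /h)
    coupling partner + catalyst intermediate A → catalyst intermediate B (k = 250 /M/h)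
    catalyst intermediate D → free catalyst + target (k = 47.0 /h)

From amber to red the scavenger order comes out at 0.00365. With so small an order, red stopped at 5.0 h should match north's reading then, 28.9% reacted, and it gives 29.6%, against a scatter of 1 point. In amber at 8.00 h, which holds more released group than teal or red, catalyst intermediate C goes back with a rate constant of 0.126 /h, against 53 /h onward to catalyst intermediate D. In amber that way back makes no difference: back over onward, with catalyst intermediate C dropping out, is 0.00238.

The earlier runs and the new flask were generated by integration on assumed constants, noise included.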